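**Plan**

- Retrosynthesis: after removal of two MOM groups, ring B is cut at C1'–C2', C3'–C4' and C4'–C5' into cyclobutenone 13 and ynol ether 17.
- Enabling feature: ring B is oxygenated at C2', C4' and C6'. C4'–OH sits between the prenyl carbon C3' and C5'–H, with C2'–OMe meta to it and the benzofuran C2 on C1'. This is the pattern of a ketene-derived phenol carbon flanked by an ynol ether carbon and a cyclobutenone CH2.
- 13 goes back to the 2-arylcyclobutane-1,3-dione 12, to the arylketene/ethoxyacetylene (2+2) adduct 11 and to benzofuranylacetic acid 7. The furan ring comes from 2,4-dihydroxyacetophenone and chloroacetone.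
- Forward order: furan ring (step 2), side-chain transposition (steps 3–4), four-membered ring (step 5), hydrolysis and re-protection (steps 6–7), ynol ether (step 8), ring B (step 9), deprotection (step 10).
- Stereochemistry: the target has no stereocentre and no stereogenic alkene. The only stereocentres on the way (C4 of 11 and of 19, both racemic) are destroyed again.

Key step: step 9

**Route**

Step 1
Reactants: 1 2,4-dihydroxyacetophenone
Product: 2 1-[2-hydroxy-4-(methoxymethoxy)phenyl]ethanone
Conditions: MOMCl (1.1 equiv), K2CO3, acetone, 0 °C to rt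
Reagents that add atoms: chloromethyl methyl ether, COCCl
Why: Williamson-type O-alkylation; the 2-hydroxyl is tied up in a hydrogen bond to the acetyl carbonyl and is less acidic, so the chloromethyl ether should react at the free 4-hydroxyl only.

Step 2
Reactants: 2 1-[2-hydroxy-4-(methoxymethoxy)phenyl]ethanone; 3 chloroacetone
Product: 5 1-[6-(methoxymethoxy)-3-methyl-1-benzofuran-2-yl]ethanone, via aryloxyacetone 4 (not isolated)
Conditions: K2CO3, KI (cat.), MeCN, reflux
Reagents that add atoms: none
Why: Williamson ether synthesis followed in the same flask by intramolecular aldol condensation (Rap–Stoermer-type benzofuran synthesis); the O–CH2–C=O methylene of 4 is acidic enough to add to the aryl ketone, and loss of water aromatises the furan ring with the former acetyl methyl at C3.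

Step 3
Reactants: 5 1-[6-(methoxymethoxy)-3-methyl-1-benzofuran-2-yl]ethanone
Product: 6 2-[6-(methoxymethoxy)-3-methyl-1-benzofuran-2-yl]-1-(morpholin-4-yl)ethanethione
Conditions: S8, morpholine, 125 °C
Reagents that add atoms: sulfur, S1SSSSSSS1; morpholine, C1COCCN1
Why: Willgerodt–Kindler reaction; the enamine of the methyl ketone is thiated and the oxidised carbon migrates to the chain end, which should give the thioacetmorpholide while the base-stable MOM acetal and the furan ring stay untouched.

Step 4
Reactants: 6 2-[6-(methoxymethoxy)-3-methyl-1-benzofuran-2-yl]-1-(morpholin-4-yl)ethanethione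
Product: 7 [6-(methoxymethoxy)-3-methyl-1-benzofuran-2-yl]acetic acid
Conditions: KOH, EtOH/H2O, reflux; then 1 M HCl, 0 °C, to pH 3
Reagents that add atoms: potassium hydroxide, [K+].[OH-]; water, O
Why: Base hydrolysis of a thioamide to the carboxylate (addition–elimination at the thiocarbonyl); the MOM acetal is inert to hydroxide and the brief cold acidification should not cleave it.

Step 5
Reactants: 7 [6-(methoxymethoxy)-3-methyl-1-benzofuran-2-yl]acetic acid; 8 ethoxyacetylene
Product: 11 rac-3-ethoxy-4-[6-(methoxymethoxy)-3-methyl-1-benzofuran-2-yl]cyclobut-2-en-1-one, via acid chloride 9 (not isolated), via arylketene 10 (not isolated)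
Conditions: 1-chloro-N,N,2-trimethylprop-1-en-1-amine (1.0 equiv), CH2Cl2, 0 °C to rt; then slow addition to 8 (3 equiv) and Et3N (1.5 equiv), Et2O, 0 °C to rt
Reagents that add atoms: none
Why: Neutral acid chloride formation, amine-mediated dehydrochlorination to the aryl ketene and ketene–alkyne (2+2) cycloaddition; the nucleophilic CH carbon of ethoxyacetylene bonds to the ketene carbonyl carbon, which places ethoxy at C3 and the aryl group at C4, and the racemic C4 centre is erased in step 6.

Step 6
Reactants: 11 rac-3-ethoxy-4-[6-(methoxymethoxy)-3-methyl-1-benzofuran-2-yl]cyclobut-2-en-1-one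
Product: 12 3-hydroxy-2-(6-hydroxy-3-methyl-1-benzofuran-2-yl)cyclobut-2-en-1-one
Conditions: 2 M HCl (aq)/THF, 45 °C
Reagents that add atoms: water, O
Why: Acid hydrolysis of a vinylogous ester (water adds at C3, ethanol leaves) gives the cyclobutane-1,3-dione, which should rest as the aryl-conjugated enol 12; the aryl MOM acetal is cleaved on purpose in the same operation, so no selectivity between two acid-labile groups is asked for.

Step 7
Reactants: 12 3-hydroxy-2-(6-hydroxy-3-methyl-1-benzofuran-2-yl)cyclobut-2-en-1-one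
Product: 13 3-(methoxymethoxy)-2-[6-(methoxymethoxy)-3-methyl-1-benzofuran-2-yl]cyclobut-2-en-1-one
Conditions: MOMCl (2.5 equiv), iPr2NEt (3 equiv), CH2Cl2, 0 °C to rt
Reagents that add atoms: chloromethyl methyl ether, COCCl
Why: O-alkylation of a vinylogous acid and of a phenol with a hard alkylating agent; the enolate of 12 is symmetrical, so only one enol ether can form, and the amine base suffices for both hydroxyls.

Step 8
Reactants: 14 chloroacetaldehyde dimethyl acetal; 15 prenyl bromide (1-bromo-3-methylbut-2-ene)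
Product: 17 1-methoxy-5-methylhex-4-en-1-yne, via lithium methoxyacetylide 16 (not isolated)
Conditions: LiNEt2 (3.1 equiv, from Et2NH and n-BuLi), THF, 0 °C; then 15, DMPU, −20 °C to rt
Reagents that add atoms: none
Why: Two base-induced eliminations (methanol, then HCl) and deprotonation give lithium methoxyacetylide, which should be alkylated by SN2 displacement at the primary allylic carbon of prenyl bromide in the presence of the dipolar cosolvent.

Step 9
Reactants: 13 3-(methoxymethoxy)-2-[6-(methoxymethoxy)-3-methyl-1-benzofuran-2-yl]cyclobut-2-en-1-one; 17 1-methoxy-5-methylhex-4-en-1-yne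
Product: 22 3-methoxy-5-(methoxymethoxy)-4-[6-(methoxymethoxy)-3-methyl-1-benzofuran-2-yl]-2-(3-methylbut-2-en-1-yl)phenol, via vinylketene 18 (not isolated), via vinylcyclobutenone 19 (not isolated), via dienylketene 20 (not isolated), via cyclohexadienone 21 (not isolated)
Conditions: 17 (2.5 equiv), toluene, 80 °C then 110 °C, sealed tube
Reagents that add atoms: none
Why: Proposed new method: heating should open 13 by a conrotatory 4-electron electrocyclic reaction to vinylketene 18, whose ketene C=C adds ynol ether 17 in a (2+2) step to give 19; this opens to dienylketene 20, which closes ring B by a thermal disrotatory 6-electron electrocyclisation (new bond C4'–C5') and enolises from 21 to the phenol. The closest known reaction type is the Danheiser benzannulation of 3-alkyl and 2,3-dialkyl cyclobutenones with alkoxyalkynes; a 3-alkoxy-2-heteroaryl cyclobutenone is a new substrate class, but its 3-oxygen is only cross-conjugated to the ketene and should leave the ketene carbonyl carbon electrophilic. No stereocentre survives, since the quaternary carbon of 19 becomes C1' of the planar arene. The step needs regioselectivity in the (2+2) addition, and the polarisation of the ynol ether secures it: its nucleophilic carbon (the one bearing the prenyl CH2) bonds to the ketene carbonyl carbon (C3'–C4') and its methoxy-bearing carbon to the benzofuranyl carbon (C1'–C2'). It also needs chemoselectivity, which should follow from the much higher reactivity of the ynol ether than of the prenyl alkene towards ketenes, from the methyl ether having no β-hydrogen for a retro-ene loss, and from the C3 methyl of the benzofuran, which blocks aromatisation of any closure onto the furan ring so that the reversible ring openings funnel into 22.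

Step 10
Reactants: 22 3-methoxy-5-(methoxymethoxy)-4-[6-(methoxymethoxy)-3-methyl-1-benzofuran-2-yl]-2-(3-methylbut-2-en-1-yl)phenol
Product: 23 glycybenzofuran, 4-(6-hydroxy-3-methyl-1-benzofuran-2-yl)-5-methoxy-6-(3-methylbut-2-en-1-yl)benzene-1,3-diol
Conditions: 3 M HCl (aq)/MeOH, 40 °C
Reagents that add atoms: none
Why: Acid-catalysed acetal exchange with methanol frees both phenols; at this acid strength and temperature acetal cleavage should be faster than protonation of the trisubstituted prenyl alkene.

**Compound list**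

1 | 2,4-dihydroxyacetophenone | CC(=O)c1ccc(O)cc1O | starting material
2 | 1-[2-hydroxy-4-(methoxymethoxy)phenyl]ethanone | COCOc1ccc(C(C)=O)c(O)c1 | intermediate
3 | chloroacetone | CC(=O)CCl | starting material
4 | 1-[4-(methoxymethoxy)-2-(2-oxopropoxy)phenyl]ethanone (aryloxyacetone, not isolated) | COCOc1ccc(C(C)=O)c(OCC(C)=O)c1 | intermediate
5 | 1-[6-(methoxymethoxy)-3-methyl-1-benzofuran-2-yl]ethanone | COCOc1ccc2c(C)c(C(C)=O)oc2c1 | intermediate
6 | 2-[6-(methoxymethoxy)-3-methyl-1-benzofuran-2-yl]-1-(morpholin-4-yl)ethanethione | COCOc1ccc2c(C)c(CC(=S)N3CCOCC3)oc2c1 | intermediate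
7 | [6-(methoxymethoxy)-3-methyl-1-benzofuran-2-yl]acetic acid | COCOc1ccc2c(C)c(CC(=O)O)oc2c1 | intermediate
8 | ethoxyacetylene | CCOC#C | starting material
9 | [6-(methoxymethoxy)-3-methyl-1-benzofuran-2-yl]acetyl chloride (not isolated) | COCOc1ccc2c(C)c(CC(=O)Cl)oc2c1 | intermediate
10 | 2-[6-(methoxymethoxy)-3-methyl-1-benzofuran-2-yl]ethen-1-one (arylketene, not isolated) | COCOc1ccc2c(C)c(C=C=O)oc2c1 | intermediate
11 | rac-3-ethoxy-4-[6-(methoxymethoxy)-3-methyl-1-benzofuran-2-yl]cyclobut-2-en-1-one (racemic at C4) | CCOC1=CC(=O)C1c1oc2cc(OCOC)ccc2c1C | intermediate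
12 | 3-hydroxy-2-(6-hydroxy-3-methyl-1-benzofuran-2-yl)cyclobut-2-en-1-one (enol of the 2-arylcyclobutane-1,3-dione) | OC1=C(c2oc3cc(O)ccc3c2C)C(=O)C1 | intermediate
13 | 3-(methoxymethoxy)-2-[6-(methoxymethoxy)-3-methyl-1-benzofuran-2-yl]cyclobut-2-en-1-one | COCOC1=C(c2oc3cc(OCOC)ccc3c2C)C(=O)C1 | intermediate
14 | chloroacetaldehyde dimethyl acetal | COC(CCl)OC | starting material
15 | prenyl bromide | CC(C)=CCBr | starting material
16 | lithium methoxyacetylide (not isolated) | [Li]C#COC | intermediate
17 | 1-methoxy-5-methylhex-4-en-1-yne | COC#CCC=C(C)C | intermediate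
18 | 3-(methoxymethoxy)-2-[6-(methoxymethoxy)-3-methyl-1-benzofuran-2-yl]buta-1,3-dien-1-one (vinylketene, not isolated) | C=C(OCOC)C(=C=O)c1oc2cc(OCOC)ccc2c1C | intermediate
19 | rac-3-methoxy-4-[1-(methoxymethoxy)ethenyl]-4-[6-(methoxymethoxy)-3-methyl-1-benzofuran-2-yl]-2-(3-methylbut-2-en-1-yl)cyclobut-2-en-1-one (vinylcyclobutenone, racemic at C4, not isolated) | COC1=C(CC=C(C)C)C(=O)C1(C(=C)OCOC)c1oc2cc(OCOC)ccc2c1C | intermediate
20 | 3-methoxy-5-(methoxymethoxy)-4-[6-(methoxymethoxy)-3-methyl-1-benzofuran-2-yl]-2-(3-methylbut-2-en-1-yl)hexa-1,3,5-trien-1-one (dienylketene, isomer with ketene carbon and alkoxyvinyl group cis, not isolated) | C=C(OCOC)/C(c1oc2cc(OCOC)ccc2c1C)=C(OC)\C(CC=C(C)C)=C=O | intermediate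
21 | 3-methoxy-5-(methoxymethoxy)-4-[6-(methoxymethoxy)-3-methyl-1-benzofuran-2-yl]-2-(3-methylbut-2-en-1-yl)cyclohexa-2,4-dien-1-one (not isolated) | COC1=C(CC=C(C)C)C(=O)CC(OCOC)=C1c1oc2cc(OCOC)ccc2c1C | intermediate
22 | 3-methoxy-5-(methoxymethoxy)-4-[6-(methoxymethoxy)-3-methyl-1-benzofuran-2-yl]-2-(3-methylbut-2-en-1-yl)phenol | COc1c(CC=C(C)C)c(O)cc(OCOC)c1-c1oc2cc(OCOC)ccc2c1C | intermediate
23 | glycybenzofuran | COc1c(CC=C(C)C)c(O)cc(O)c1-c1oc2cc(O)ccc2c1C | target

**Totals**

Total step count: 10. Longest linear sequence: 9 steps (steps 1–7, 9 and 10, from 2,4-dihydroxyacetophenone); step 8 is a one-step side branch.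

**Steps most likely to fail**

Step 9. The donor-substituted cyclobutenone may open too slowly, so that loss of the MOM enol ether or dimerisation of the vinylketene outruns its capture by the ynol ether. The fallback generates the vinylketene at room temperature by the diazo ketone (photochemical Wolff rearrangement) version of the annulation, which is established for unsaturated α-diazo ketones. It sets out from 5 and rejoins the route at 23.
- Claisen condensation of 5 with ethyl acetate (NaH, THF) should give 1-[6-(methoxymethoxy)-3-methyl-1-benzofuran-2-yl]butane-1,3-dione F1.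
- Diazo transfer (4-acetamidobenzenesulfonyl azide, Et3N, MeCN) should give 2-diazo-1-[6-(methoxymethoxy)-3-methyl-1-benzofuran-2-yl]butane-1,3-dione F2.
- Enol silylation of the acetyl group (iPr3SiOTf, Et3N, CH2Cl2, 0 °C) should give 2-diazo-1-[6-(methoxymethoxy)-3-methyl-1-benzofuran-2-yl]-3-[(triisopropylsilyl)oxy]but-3-en-1-one F3.
- Irradiation of F3 with excess 17 in 1,2-dichloroethane at rt, then warming to 80 °C, should extrude nitrogen and, by aryl migration, give 2-[6-(methoxymethoxy)-3-methyl-1-benzofuran-2-yl]-3-[(triisopropylsilyl)oxy]buta-1,3-dien-1-one F4.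
- F4 should follow the cascade of step 9 to 3-methoxy-4-[6-(methoxymethoxy)-3-methyl-1-benzofuran-2-yl]-2-(3-methylbut-2-en-1-yl)-5-[(triisopropylsilyl)oxy]phenol F5.
- Bu4NF in THF at 0 °C should give 5-methoxy-4-[6-(methoxymethoxy)-3-methyl-1-benzofuran-2-yl]-6-(3-methylbut-2-en-1-yl)benzene-1,3-diol F6, and the conditions of step 10 then give 23.

Step 5. Dimerisation of the aryl ketene, or its interception by the amine and chloride present, may outrun the cycloaddition with ethoxyacetylene. The fallback forms the same ketene without base or acid chloride. It sets out from 5 and rejoins the route at 11.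
- Trifluoroacetylation of 5 (LiN(SiMe3)2, THF, −78 °C, then 2,2,2-trifluoroethyl trifluoroacetate) should give 4,4,4-trifluoro-1-[6-(methoxymethoxy)-3-methyl-1-benzofuran-2-yl]butane-1,3-dione F7.
- Deacylative diazo transfer (MsN3, Et3N, H2O, MeCN) should give 2-diazo-1-[6-(methoxymethoxy)-3-methyl-1-benzofuran-2-yl]ethanone F8.
- Irradiation of F8 in CH2Cl2 at rt with excess 8 should give ketene 10 by Wolff rearrangement, which is trapped as 11.

Step 10. Protonation of the prenyl alkene and capture of the cation by the neighbouring C4' hydroxyl (chroman ring closure) may compete with acetal cleavage. The fallback moves to silyl protection so that the last step is fluoride-mediated. It sets out from 12 and rejoins the route at 23.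
- iPr3SiOTf (2.2 equiv) and 2,6-lutidine in CH2Cl2 at −78 to 0 °C should give 3-[(triisopropylsilyl)oxy]-2-{3-methyl-6-[(triisopropylsilyl)oxy]-1-benzofuran-2-yl}cyclobut-2-en-1-one F9.
- Annulation of F9 with 17 under the conditions of step 9 should give 3-methoxy-2-(3-methylbut-2-en-1-yl)-4-{3-methyl-6-[(triisopropylsilyl)oxy]-1-benzofuran-2-yl}-5-[(triisopropylsilyl)oxy]phenol F10.
- Bu4NF buffered with AcOH in THF at 0 °C should give 23.

**Further compounds**

F1 | step 9 | 1-[6-(methoxymethoxy)-3-methyl-1-benzofuran-2-yl]butane-1,3-dione | CC(=O)CC(=O)c1oc2cc(OCOC)ccc2c1C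
F2 | step 9 | 2-diazo-1-[6-(methoxymethoxy)-3-methyl-1-benzofuran-2-yl]butane-1,3-dione | CC(=O)C(=[N+]=[N-])C(=O)c1oc2cc(OCOC)ccc2c1C
F3 | step 9 | 2-diazo-1-[6-(methoxymethoxy)-3-methyl-1-benzofuran-2-yl]-3-[(triisopropylsilyl)oxy]but-3-en-1-one | C=C(O[Si](C(C)C)(C(C)C)C(C)C)C(=[N+]=[N-])C(=O)c1oc2cc(OCOC)ccc2c1C
F4 | step 9 | 2-[6-(methoxymethoxy)-3-methyl-1-benzofuran-2-yl]-3-[(triisopropylsilyl)oxy]buta-1,3-dien-1-one | C=C(O[Si](C(C)C)(C(C)C)C(C)C)C(=C=O)c1oc2cc(OCOC)ccc2c1C
F5 | step 9 | 3-methoxy-4-[6-(methoxymethoxy)-3-methyl-1-benzofuran-2-yl]-2-(3-methylbut-2-en-1-yl)-5-[(triisopropylsilyl)oxy]phenol | COc1c(CC=C(C)C)c(O)cc(O[Si](C(C)C)(C(C)C)C(C)C)c1-c1oc2cc(OCOC)ccc2c1C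
F6 | step 9 | 5-methoxy-4-[6-(methoxymethoxy)-3-methyl-1-benzofuran-2-yl]-6-(3-methylbut-2-en-1-yl)benzene-1,3-diol | COc1c(CC=C(C)C)c(O)cc(O)c1-c1oc2cc(OCOC)ccc2c1C
F7 | step 5 | 4,4,4-trifluoro-1-[6-(methoxymethoxy)-3-methyl-1-benzofuran-2-yl]butane-1,3-dione | O=C(CC(=O)C(F)(F)F)c1oc2cc(OCOC)ccc2c1C
F8 | step 5 | 2-diazo-1-[6-(methoxymethoxy)-3-methyl-1-benzofuran-2-yl]ethanone | [N-]=[N+]=CC(=O)c1oc2cc(OCOC)ccc2c1C
F9 | step 10 | 3-[(triisopropylsilyl)oxy]-2-{3-methyl-6-[(triisopropylsilyl)oxy]-1-benzofuran-2-yl}cyclobut-2-en-1-one | CC(C)[Si](OC1=C(c2oc3cc(O[Si](C(C)C)(C(C)C)C(C)C)ccc3c2C)C(=O)C1)(C(C)C)C(C)C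
F10 | step 10 | 3-methoxy-2-(3-methylbut-2-en-1-yl)-4-{3-methyl-6-[(triisopropylsilyl)oxy]-1-benzofuran-2-yl}-5-[(triisopropylsilyl)oxy]phenol | COc1c(CC=C(C)C)c(O)cc(O[Si](C(C)C)(C(C)C)C(C)C)c1-c1oc2cc(O[Si](C(C)C)(C(C)C)C(C)C)ccc2c1C
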